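The numbers in the tables come from a simulation with constants of no real substance; noise was put on by code.

Amounts first: in the south-west run at 2.00 h substrate reads 23% and target 20%, so 57.0% of the charge stands between them, and the lag of target suggests that this material waits there as intermediate for partner.

| setting | south-west | east | west | flask |
|---|---|---|---|---|
| substrate | 0.28 M | 0.44 M | 0.20 M | 0.20 M |
| partner | 0.70 equiv | 0.70 equiv | 0.35 equiv | 0.700 equiv |
| remark | run made earlier | run made earlier | run made earlier |  |
| time |  |  |  | 6.0 h |

| run | time / h | target / % | substrate / % |
|---|---|---|---|
| south-west | 0.417 | 2 | 74 |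
| south-west | 0.667 | 4 | 61 |
| south-west | 1.00 | 10 | 49 |
| south-west | 2.00 | 20 | 23 |
| south-west | 3.00 | 32 | 12 |
| south-west | 5.00 | 39 | 4 |
| east | 0.833 | 8 | 54 |
| east | 1.50 | 20 | 30 |
| east | 2.50 | 33 | 16 |
| east | 3.00 | 37 | 9 |
| east | 4.00 | 45 | 3 |
| east | 5.00 | 45 | 0 |
| west | 1.00 | 3 | 47 |
| west | 2.00 | 8 | 24 |
| west | 3.00 | 16 | 11 |
| west | 4.00 | 16 | 5 |
| west | 5.00 | 19 | 1 |

(scatter of a reading: 1.5 percentage points)

- a reading or a percentage of target counts all its forms, free or not

* amount of target in percent of the substrate charged, at 40 min, 2.0 h, 4.0 h and 6.0 h

Taking the rate of target as a constant times that share times c(partner), with c(partner) reckoned as the charge less the target read, the south-west run between 1.00 h and 3.00 h gives 1.38 /M/h, and the west run between 2.00 h and 4.00 h gives 1.44 /M/h. These two readings, each carrying the scatter of its slope, come from c(partner) of 0.140 M and 0.0380 M, so a rate of first order in partner is trusted here.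

Freezing c(partner) at the flask's charge, a pseudo-first-order view, gives 3.59 h as the half-life of intermediate against the partner charged. The substrate half-life read from the south-west run is 0.985 h, and the first time is longer, so intermediate should fill up much alike in the west run and the flask, both at 0.20 M.

My reckoning therefore multiplies the west readings by 2.00, which gives 16.0% at 2.0 h and 32.0% at 4.0 h, and a start growing with the square of time gives 2.67% at 40 min. The west run stops at 5.00 h, so a second way serves for 6.0 h: its reading there, doubled in the same way, gives 38.0%, and the last hour, reckoned at the rate constant of the south-west run with the share of intermediate and c(partner) frozen at their values for that moment, brings target to 43.4%.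

The forecast differs from this reckoning, with 4%, 18%, 34% and 41%, on the ground that “The limit depends on the partner charged, not on concentration.”

The flask gives 3.28%, 16.9%, 31.8% and 38.9%.

    substrate → intermediate (k = 2.07 × 10⁻⁴ /s)
    partner + intermediate → target (k = 5.12 × 10⁻⁴ /M/s)
    crystals ⇌ target, rate k3*(cs3 - [target]) while solid is left; crystals form when [target] > cs3 (solubility = 0.190 M, k = 2.12 × 10⁻⁴ /s)
    target ⇌ isomer of the product (K = 0.460, k = 2.69 × 10⁻⁵ /s)
    2 substrate → homo dimer (k = 1.90 × 10⁻⁷ /M/s)

At 0.915 h in the flask, intermediate has a half-life of 2.9 h by its reaction with partner, against the 3.59 h carried from the runs, and this half-life is longer than the 0.915 h by which the first step has half its turnover behind it, while intermediate is at that moment made 3.65 times faster than it is used up. At 6.00 h the flask holds 51.1% intermediate beside 38.9% target, and the flask with half the partner, for which the carried half-life becomes twice as long at 7.18 h, stands at 21.5% target.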